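**Plan** (locants: 3,7-dioxabicyclo[3.3.0]octan-2-one; C1 is α to C2=O, O3, C4 carries the guaiacyl ring, C5, C6H2, O7, C8 carries the catechol ring)
- Retrosynthesis: after removal of three silyl groups, the oxolane bonds O7–C8 and C1–C5 are cut together, which unravels both rings to an acyclic caffeate ester of a 1-aryl-2,3-epoxypropan-1-ol; then the ester C2–O3 is cut, then the oxirane and the vinyl–carbinol bond, back to vanillin.
- Enabling feature: O7–C6H2–C5 is a terminal oxirane in disguise (oxygen on the CH2, radical site at the ring-fusion carbon C5). C1–C8 is the α,β-pair of a cinnamoyl group whose 3,4-dioxygenated ring stabilises a radical or cation at C8, and the lactone linkage C2(=O)–O3–C4 is the tether between the two.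
- Forward: trivalent titanium opens the oxirane, the C5 radical closes 5-exo onto C1 (lactone ring), and iodine then activates C8 for capture by O7 (oxolane ring) in the same flask.
- Stereochemistry: C4 is set by a Sharpless kinetic-resolution epoxidation with D-(−)-diisopropyl tartrate; C5, C1 and C8 are relayed from C4 in the cascade (aryl trans to the CH2O arm, cis ring fusion, aryl at C8 on the convex face).

Key step: step 6

**Step 1**
Reactants: 1 vanillin (4-hydroxy-3-methoxybenzaldehyde)
Product: 2 4-[(tert-butyldimethylsilyl)oxy]-3-methoxybenzaldehyde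
Conditions: TBSCl, imidazole, DMF, rt
Reagents that add atoms: tert-butyldimethylsilyl chloride, CC(C)(C)[Si](C)(C)Cl
Why: Imidazole-promoted O-silylation of the phenol (silyl ether formation) masks the acidic OH for the organometallic and radical steps and leaves the aldehyde untouched.

**Step 2**
Reactants: 2 4-[(tert-butyldimethylsilyl)oxy]-3-methoxybenzaldehyde; 3 vinylmagnesium bromide
Product: 4 rac-1-{4-[(tert-butyldimethylsilyl)oxy]-3-methoxyphenyl}prop-2-en-1-ol
Conditions: CH2=CHMgBr, THF, −78 to 0 °C; aq NH4Cl
Reagents that add atoms: none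
Why: Grignard 1,2-addition to the aldehyde gives the racemic secondary allylic alcohol, and the aryl silyl ether should tolerate the reagent at low temperature.

**Step 3**
Reactants: 4 rac-1-{4-[(tert-butyldimethylsilyl)oxy]-3-methoxyphenyl}prop-2-en-1-ol
Product: 5 (R)-{4-[(tert-butyldimethylsilyl)oxy]-3-methoxyphenyl}[(2S)-oxiran-2-yl]methanol (erythro epoxy alcohol)
Conditions: Ti(OiPr)4 (0.2 equiv), D-(−)-diisopropyl tartrate (0.25 equiv), tBuOOH (0.45 equiv), 4 Å MS, CH2Cl2, −20 °C; stopped below half conversion
Reagents that add atoms: tert-butyl hydroperoxide, CC(C)(C)OO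
Why: Sharpless asymmetric epoxidation run as a kinetic resolution, in which the (S)-enantiomer of 4 should be epoxidised much faster with the D-tartrate and give the erythro epoxy alcohol (the (R)-enantiomer of 4 stays behind and is separated), so the carbinol centre that becomes C4 is set by the reagent, while the oxirane carbon configuration is of no consequence because it becomes a planar radical in step 6.

**Step 4**
Reactants: 6 caffeic acid ((E)-3-(3,4-dihydroxyphenyl)prop-2-enoic acid)
Product: 8 (E)-3-{3,4-bis[(tert-butyldimethylsilyl)oxy]phenyl}prop-2-enoic acid, via tris-silyl ester 7 (not isolated)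
Conditions: TBSCl (3.3 equiv), imidazole, DMF, rt; then AcOH/THF/H2O, rt
Reagents that add atoms: tert-butyldimethylsilyl chloride, CC(C)(C)[Si](C)(C)Cl
Why: Exhaustive silylation followed by selective hydrolysis of the silyl ester, which should cleave far faster than the two aryl silyl ethers, frees only the carboxylic acid.

**Step 5**
Reactants: 5 (R)-{4-[(tert-butyldimethylsilyl)oxy]-3-methoxyphenyl}[(2S)-oxiran-2-yl]methanol; 8 (E)-3-{3,4-bis[(tert-butyldimethylsilyl)oxy]phenyl}prop-2-enoic acid
Product: 9 (R)-{4-[(tert-butyldimethylsilyl)oxy]-3-methoxyphenyl}[(2S)-oxiran-2-yl]methyl (E)-3-{3,4-bis[(tert-butyldimethylsilyl)oxy]phenyl}prop-2-enoate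
Conditions: DCC, DMAP (cat.), CH2Cl2, 0 °C to rt
Reagents that add atoms: none
Why: Steglich esterification acylates the secondary alcohol without touching its C–O bond (retention at the carbinol centre), and the neutral conditions should spare the oxirane and the silyl ethers.

**Step 6**
Reactants: 9 (R)-{4-[(tert-butyldimethylsilyl)oxy]-3-methoxyphenyl}[(2S)-oxiran-2-yl]methyl (E)-3-{3,4-bis[(tert-butyldimethylsilyl)oxy]phenyl}prop-2-enoate
Product: 12 (1S,4S,5R,8S)-8-{3,4-bis[(tert-butyldimethylsilyl)oxy]phenyl}-4-{4-[(tert-butyldimethylsilyl)oxy]-3-methoxyphenyl}-3,7-dioxabicyclo[3.3.0]octan-2-one, via bis-titanium lactone 10 (not isolated), via benzylic iodide 11 (not isolated)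
Conditions: Cp2TiCl2 (2.5 equiv), Zn dust, THF, rt; the green Cp2TiCl solution added over 4 h to 9 in THF (0.01 M), 40 °C; then I2 (2 equiv), rt
Reagents that add atoms: none
Why: Proposed new method: Cp2TiCl (trivalent titanium) should open the terminal oxirane by single-electron transfer at its more substituted carbon; the secondary radical at C5 should add 5-exo-trig to the α-carbon of the cinnamoyl double bond, which closes the γ-lactone through the ester tether and places the new radical at the benzylic carbon C8; after capture as the benzyl–titanium species 10, iodine should convert C8 into the iodide 11, whose ionisation (helped by the electron-rich aryl group) lets the titanium alkoxide oxygen close the oxolane by 5-exo-tet attack. The closest known reaction type is the titanocene-mediated radical cyclisation of epoxy cinnamyl ethers followed by iodine-induced etherification to furofurans; new here is the acyloxy tether, which delivers the lactone directly but should slow ring closure because the ester must leave its preferred Z rotamer. C5 and C1 are set in the radical closure under control of the existing C4 centre: a chair-like transition state with the C4 aryl group pseudo-equatorial should put the CH2O–Ti arm trans to that aryl group and cis to the new benzylic arm, and only this cis isomer can go on to the bicycle. C8 is set in the ether closure, where the planar benzylic cation should be attacked so that the aryl group ends on the convex face of the cis-fused bicycle. The step needs attack at the α- and not the β-carbon of the cinnamate (secured by formation of the benzylic radical instead of a 6-endo α-ester radical, as in radical additions to cinnamic acid derivatives) and cyclisation ahead of reduction of the first radical (secured by slow addition of the titanium reagent at high dilution with mild heating).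

**Step 7**
Reactants: 12 (1S,4S,5R,8S)-8-{3,4-bis[(tert-butyldimethylsilyl)oxy]phenyl}-4-{4-[(tert-butyldimethylsilyl)oxy]-3-methoxyphenyl}-3,7-dioxabicyclo[3.3.0]octan-2-one
Product: 13 (1S,4S,5R,8S)-8-(3,4-dihydroxyphenyl)-4-(4-hydroxy-3-methoxyphenyl)-3,7-dioxabicyclo[3.3.0]octan-2-one (target)
Conditions: HF·pyridine, THF/pyridine, 0 °C to rt
Reagents that add atoms: none
Why: Fluoride-driven cleavage of the three aryl silyl ethers (Si–F bond formation) under buffered, non-basic conditions should free the phenols without forming phenoxides para to the benzylic C–O bonds, and no stereocentre takes part.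

**Compound list**
1 | vanillin (4-hydroxy-3-methoxybenzaldehyde) | COc1cc(C=O)ccc1O | starting material
2 | 4-[(tert-butyldimethylsilyl)oxy]-3-methoxybenzaldehyde | COc1cc(C=O)ccc1O[Si](C)(C)C(C)(C)C | intermediate
3 | vinylmagnesium bromide | C=C[Mg]Br | starting material
4 | rac-1-{4-[(tert-butyldimethylsilyl)oxy]-3-methoxyphenyl}prop-2-en-1-ol | COc1cc(C(O)C=C)ccc1O[Si](C)(C)C(C)(C)C | intermediate
5 | (R)-{4-[(tert-butyldimethylsilyl)oxy]-3-methoxyphenyl}[(2S)-oxiran-2-yl]methanol | COc1cc([C@@H](O)[C@@H]2CO2)ccc1O[Si](C)(C)C(C)(C)C | intermediate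
6 | caffeic acid, (E)-3-(3,4-dihydroxyphenyl)prop-2-enoic acid | O=C(O)/C=C/c1ccc(O)c(O)c1 | starting material
7 | tert-butyldimethylsilyl (E)-3-{3,4-bis[(tert-butyldimethylsilyl)oxy]phenyl}prop-2-enoate (tris-silyl ester, not isolated) | O=C(O[Si](C)(C)C(C)(C)C)/C=C/c1ccc(O[Si](C)(C)C(C)(C)C)c(O[Si](C)(C)C(C)(C)C)c1 | intermediate
8 | (E)-3-{3,4-bis[(tert-butyldimethylsilyl)oxy]phenyl}prop-2-enoic acid | O=C(O)/C=C/c1ccc(O[Si](C)(C)C(C)(C)C)c(O[Si](C)(C)C(C)(C)C)c1 | intermediate
9 | (R)-{4-[(tert-butyldimethylsilyl)oxy]-3-methoxyphenyl}[(2S)-oxiran-2-yl]methyl (E)-3-{3,4-bis[(tert-butyldimethylsilyl)oxy]phenyl}prop-2-enoate | COc1cc([C@@H](OC(=O)/C=C/c2ccc(O[Si](C)(C)C(C)(C)C)c(O[Si](C)(C)C(C)(C)C)c2)[C@@H]2CO2)ccc1O[Si](C)(C)C(C)(C)C | intermediate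
10 | bis-titanium lactone (not isolated): 4,5-trans-3,4-cis γ-lactone (C5 S, C4 R) with the silylated guaiacyl ring at C5, a CH2–O–Ti(Cl)Cp2 arm at C4 and a CH(aryl)–Ti(Cl)Cp2 arm at C3 (aryl = 3,4-bis(silyloxy)phenyl; both epimers at the benzylic carbon; tetravalent titanium) | COc1cc([C@H]2OC(=O)[C@H](C(c3ccc(O[Si](C)(C)C(C)(C)C)c(O[Si](C)(C)C(C)(C)C)c3)[Ti](Cl)(C3C=CC=C3)C3C=CC=C3)[C@@H]2CO[Ti](Cl)(C2C=CC=C2)C2C=CC=C2)ccc1O[Si](C)(C)C(C)(C)C | intermediate
11 | benzylic iodide (not isolated): the same lactone with CH(I)(aryl) at C3 and the CH2–O–Ti(Cl)Cp2 arm at C4 (both epimers at the iodide carbon) | COc1cc([C@H]2OC(=O)[C@H](C(I)c3ccc(O[Si](C)(C)C(C)(C)C)c(O[Si](C)(C)C(C)(C)C)c3)[C@@H]2CO[Ti](Cl)(C2C=CC=C2)C2C=CC=C2)ccc1O[Si](C)(C)C(C)(C)C | intermediate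
12 | (1S,4S,5R,8S)-8-{3,4-bis[(tert-butyldimethylsilyl)oxy]phenyl}-4-{4-[(tert-butyldimethylsilyl)oxy]-3-methoxyphenyl}-3,7-dioxabicyclo[3.3.0]octan-2-one | COc1cc([C@H]2OC(=O)[C@H]3[C@@H]2CO[C@@H]3c2ccc(O[Si](C)(C)C(C)(C)C)c(O[Si](C)(C)C(C)(C)C)c2)ccc1O[Si](C)(C)C(C)(C)C | intermediate
13 | (1S,4S,5R,8S)-8-(3,4-dihydroxyphenyl)-4-(4-hydroxy-3-methoxyphenyl)-3,7-dioxabicyclo[3.3.0]octan-2-one | COc1cc([C@H]2OC(=O)[C@H]3[C@@H]2CO[C@@H]3c2ccc(O)c(O)c2)ccc1O | target

**Step count**
Total steps: 7. Longest linear sequence: 6 steps (steps 1, 2, 3, 5, 6, 7 from vanillin); step 4 is a one-step side branch.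

**Steps most likely to fail**

1. Step 6 (proposed new method). The ring closure through the ester tether may be too slow, so that the first radical is reduced by a second titanium and lost by elimination. The benzylic cation may also lose the acidic proton at C1 instead of being captured by O7, and the titanium alkoxide may transfer the acyl group. The fallback uses known chemistry and sets out from 9. Reductive acetylation of the ester (iBu2AlH, CH2Cl2, −78 °C; then Ac2O, pyridine, DMAP) should give the α-acetoxy ether F1, whose tether carbon is now sp3, so the substrate belongs to the epoxy cinnamyl ether class for which the titanocene cyclisation is established. Treatment with Cp2TiCl (from Cp2TiCl2 and Zn, THF) and then I2 should give the bicyclic acetoxy acetal F2 by the same radical closure and etherification. Oxidation with CrO3/H2SO4 in acetone (Jones oxidation, as at the end of a Ueno–Stork sequence) should hydrolyse the anomeric acetate and oxidise the lactol, and the route is rejoined at 12.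

2. Step 3. Discrimination between the two enantiomers of 4 may be insufficient near half conversion, which would erode the enantiomeric purity of the epoxide. The fallback separates resolution from epoxidation and sets out from 4. Acylation with immobilised Candida antarctica lipase B and vinyl acetate (MTBE, rt) should esterify the (R)-enantiomer and leave the (S)-allylic alcohol F3 beside the (R)-acetate F4, which is removed by chromatography. Epoxidation of F3 with Ti(OiPr)4, D-(−)-diisopropyl tartrate and tBuOOH, now a matched pair run to full conversion, should return the route at 5.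

3. Step 7. Once the para-hydroxy groups are free, the benzylic C–O bonds at C4 and C8 may ionise through quinone methides (epimerisation or lactone opening), above all if phenoxides form, and the catechol may oxidise in air. The fallback separates silicon removal from phenol release and sets out from 12. Desilylative acetylation (CsF, Ac2O, DMF, rt) should trap each phenoxide as it forms and give the tri-O-acetate F5, which can be purified. Near-neutral deacetylation (NH4OAc, MeOH/H2O, rt) should then return the route at 13.

**Further compounds**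
F1 | step 6 | (E)-1-acetoxy-3-{3,4-bis[(tert-butyldimethylsilyl)oxy]phenyl}prop-2-enyl ether of 5 (α-acetoxy ether, both epimers at the acetal carbon) | COc1cc([C@@H](OC(OC(C)=O)/C=C/c2ccc(O[Si](C)(C)C(C)(C)C)c(O[Si](C)(C)C(C)(C)C)c2)[C@@H]2CO2)ccc1O[Si](C)(C)C(C)(C)C
F2 | step 6 | (1S,4S,5R,8S)-2-acetoxy-8-{3,4-bis[(tert-butyldimethylsilyl)oxy]phenyl}-4-{4-[(tert-butyldimethylsilyl)oxy]-3-methoxyphenyl}-3,7-dioxabicyclo[3.3.0]octane (both C2 epimers) | COc1cc([C@H]2OC(OC(C)=O)[C@H]3[C@@H]2CO[C@@H]3c2ccc(O[Si](C)(C)C(C)(C)C)c(O[Si](C)(C)C(C)(C)C)c2)ccc1O[Si](C)(C)C(C)(C)C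
F3 | step 3 | (S)-1-{4-[(tert-butyldimethylsilyl)oxy]-3-methoxyphenyl}prop-2-en-1-ol | COc1cc([C@@H](O)C=C)ccc1O[Si](C)(C)C(C)(C)C
F4 | step 3 | (R)-1-{4-[(tert-butyldimethylsilyl)oxy]-3-methoxyphenyl}prop-2-en-1-yl acetate | COc1cc([C@H](OC(C)=O)C=C)ccc1O[Si](C)(C)C(C)(C)C
F5 | step 7 | (1S,4S,5R,8S)-8-(3,4-diacetoxyphenyl)-4-(4-acetoxy-3-methoxyphenyl)-3,7-dioxabicyclo[3.3.0]octan-2-one | COc1cc([C@H]2OC(=O)[C@H]3[C@@H]2CO[C@@H]3c2ccc(OC(C)=O)c(OC(C)=O)c2)ccc1OC(C)=O
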